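**Retrosynthetic overview**

- The target is reached by removing two triethylsilyl groups (O4′, O7′) from a fully assembled coumarin.
- The route rests on the 2H-pyran-2-one ring (O1–C2(=O)–C3=C4, fused to the benzene ring at C4a/C8a). This lactone and Michael acceptor is the part that basic, nucleophilic and hydridic steps would damage, so it is disconnected first, at O1–C2 and C3=C4, to a 2-hydroxybenzaldehyde carrying the complete C7 ether and (triphenylphosphoranylidene)ketene.
- The O7–C1′ aryl ether is cut to 2,4-dihydroxy-5-methoxybenzaldehyde and the (2E,4R) bis-silylated allylic alcohol, joined by Mitsunobu etherification at the non-chelated 4-OH.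
- In the side chain, the C4′ stereocentre comes from CBS reduction of the E-enone. The C4′–C5′ bond comes from a γ-silyloxy Grignard reagent and (E)-4-acetoxy-2-methylbut-2-enal, which is made from prenyl acetate.
- Ring order: the benzene ring is bought, and the pyranone ring is the only ring closed (step 9), after the side chain and its stereocentre are in place.

Key step: step 9

Assumption: 2,4-dihydroxy-5-methoxybenzaldehyde, 4-bromo-2-methylbutan-2-ol and (triphenylphosphoranylidene)ketene are taken as catalogue compounds (the bromo alcohol is otherwise one step from ethyl 3-bromopropanoate and MeMgBr).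

**Route**

Step 1
Reactants: 1 3-methylbut-2-en-1-yl acetate (prenyl acetate)
Product: 2 (2E)-3-methyl-4-oxobut-2-en-1-yl acetate
Conditions: SeO2 (1.1 equiv), 1,4-dioxane/H2O (20:1), 90 °C
Reagents that add atoms: selenium dioxide, O=[Se]=O
Why: Riley allylic oxidation (ene reaction of SeO2, then [2,3]-sigmatropic shift) takes the methyl group trans to CH2OAc through to the aldehyde, the established access to this E-configured C5 acetoxy enal, and it fixes the E geometry of the later C2′=C3′ bond.

Step 2
Reactants: 3 4-bromo-2-methylbutan-2-ol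
Product: 4 [(4-bromo-2-methylbutan-2-yl)oxy]triethylsilane
Conditions: TESOTf (1.2 equiv), 2,6-lutidine (1.5 equiv), CH2Cl2, 0 °C
Reagents that add atoms: triethylsilyl trifluoromethanesulfonate, CC[Si](CC)(CC)OS(=O)(=O)C(F)(F)F
Why: Silylation of a tertiary alcohol with a silyl triflate and a hindered base is routine and gives a bromide whose oxygen is masked for Grignard formation.

Step 3
Reactants: 4 [(4-bromo-2-methylbutan-2-yl)oxy]triethylsilane; 2 (2E)-3-methyl-4-oxobut-2-en-1-yl acetate
Product: 6 (2E)-4-hydroxy-3,7-dimethyl-7-(triethylsilyloxy)oct-2-en-1-yl acetate (racemic at C4), via [3-methyl-3-(triethylsilyloxy)butyl]magnesium bromide 5 (not isolated)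
Conditions: Mg, THF, 40 °C; then slow addition to 2 (1.0 equiv), THF, −78 °C; aq NH4Cl
Reagents that add atoms: none
Why: Grignard 1,2-addition to the aldehyde is far faster at −78 °C than attack on the acetate, so the C4–C5 bond should form cleanly and the carbinol is left racemic because its configuration is set in step 5.

Step 4
Reactants: 6 (2E)-4-hydroxy-3,7-dimethyl-7-(triethylsilyloxy)oct-2-en-1-yl acetate (racemic at C4)
Product: 7 (2E)-3,7-dimethyl-4-oxo-7-(triethylsilyloxy)oct-2-en-1-yl acetate
Conditions: Dess–Martin periodinane (1.3 equiv), NaHCO3 (4 equiv), CH2Cl2, 0 °C to rt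
Reagents that add atoms: none
Why: Dess–Martin oxidation of a secondary allylic alcohol gives the enone under buffered, near-neutral conditions that the silyl ether, the acetate and the E alkene tolerate.

Step 5
Reactants: 7 (2E)-3,7-dimethyl-4-oxo-7-(triethylsilyloxy)oct-2-en-1-yl acetate
Product: 8 (2E,4R)-4-hydroxy-3,7-dimethyl-7-(triethylsilyloxy)oct-2-en-1-yl acetate
Conditions: (S)-Me-CBS [(S)-1-methyl-3,3-diphenyltetrahydro-1H,3H-pyrrolo[1,2-c][1,3,2]oxazaborole] (0.2 equiv), catecholborane (1.8 equiv), toluene, −78 °C; MeOH quench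
Reagents that add atoms: none
Why: In the Corey–Bakshi–Shibata reduction the ketone binds the (S)-oxazaborolidine with the α-methyl alkenyl group as the large substituent against the unbranched CH2 chain, so hydride should reach the Si face of C4 and set the (4R) carbinol, while catecholborane at −78 °C spares the acetate and the alkene.

Step 6
Reactants: 8 (2E,4R)-4-hydroxy-3,7-dimethyl-7-(triethylsilyloxy)oct-2-en-1-yl acetate
Product: 9 (2E,4R)-3,7-dimethyl-4,7-bis(triethylsilyloxy)oct-2-en-1-yl acetate
Conditions: TESCl (1.3 equiv), imidazole (2.5 equiv), DMF, 0 °C to rt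
Reagents that add atoms: chlorotriethylsilane, CC[Si](CC)(CC)Cl
Why: Imidazole-promoted silylation of the secondary allylic alcohol proceeds at oxygen with retention at C4 and gives both hydroxyls the same protecting group for a single final deprotection.

Step 7
Reactants: 9 (2E,4R)-3,7-dimethyl-4,7-bis(triethylsilyloxy)oct-2-en-1-yl acetate
Product: 10 (2E,4R)-3,7-dimethyl-4,7-bis(triethylsilyloxy)oct-2-en-1-ol
Conditions: K2CO3 (0.2 equiv), MeOH, 0 °C
Reagents that add atoms: none
Why: Carbonate-catalysed methanolysis (transesterification) removes the primary acetate, the triethylsilyl ethers survive catalytic carbonate at 0 °C, and they cannot migrate to O1 because O1 and O4 are held trans across the E alkene.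

Step 8
Reactants: 10 (2E,4R)-3,7-dimethyl-4,7-bis(triethylsilyloxy)oct-2-en-1-ol; 11 2,4-dihydroxy-5-methoxybenzaldehyde
Product: 12 2-hydroxy-5-methoxy-4-{[(2E,4R)-3,7-dimethyl-4,7-bis(triethylsilyloxy)oct-2-en-1-yl]oxy}benzaldehyde
Conditions: PPh3 (1.3 equiv), DIAD (1.3 equiv), 11 (1.2 equiv), THF, 0 °C to rt
Reagents that add atoms: none
Why: Mitsunobu etherification of the primary allylic alcohol proceeds by SN2 at C1′ and should select the 4-OH, which is the more acidic phenol, because the 2-OH is tied up in a hydrogen bond to the formyl group.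

Step 9
Reactants: 12 2-hydroxy-5-methoxy-4-{[(2E,4R)-3,7-dimethyl-4,7-bis(triethylsilyloxy)oct-2-en-1-yl]oxy}benzaldehyde; 13 (triphenylphosphoranylidene)ketene
Product: 16 7-{[(2E,4R)-3,7-dimethyl-4,7-bis(triethylsilyloxy)oct-2-en-1-yl]oxy}-6-methoxy-2H-chromen-2-one, via aryl (triphenylphosphoranylidene)acetate 14 (not isolated), via fused oxaphosphetane 15 (not isolated)
Conditions: 13 (1.2 equiv), toluene, 80 °C, argon
Reagents that add atoms: (triphenylphosphoranylidene)ketene (compound 13), O=C=C=P(c1ccccc1)(c1ccccc1)c1ccccc1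
Why: The phenolic O–H of 12 adds across the C=C bond of the cumulated ylide 13 (protonation at the ylide carbon, then capture of the ketene carbon by the phenoxide), which makes the O1–C2 bond and gives the aryl ester-stabilised ylide 14. The ylide carbon of 14 then attacks the neighbouring formyl carbon in a 6-exo-trig closure of the pyran-2-one ring, and the oxaphosphetane 15 collapses to the C3=C4 double bond with loss of triphenylphosphine oxide, so the sequence is a tandem acylation and intramolecular Wittig olefination. The closest known reaction type is the coumarin synthesis from salicylaldehydes and (triphenylphosphoranylidene)ketene. No stereocentre is created: the cis geometry at C3=C4 is imposed by the six-membered ring, and the (4′R) centre and the E alkene of the side chain are not involved. The step needs chemoselectivity for the phenol over other O–H groups and regiocontrol of ring closure; the first is secured by the triethylsilyl ethers at O4′ and O7′, the second by the ortho relationship of OH and CHO. The neutral medium at 80 °C lies far below the temperature at which the allyl aryl ether would undergo aromatic Claisen rearrangement.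

Step 10
Reactants: 16 7-{[(2E,4R)-3,7-dimethyl-4,7-bis(triethylsilyloxy)oct-2-en-1-yl]oxy}-6-methoxy-2H-chromen-2-one
Product: 17 7-{[(2E,4R)-4,7-dihydroxy-3,7-dimethyloct-2-en-1-yl]oxy}-6-methoxy-2H-chromen-2-one
Conditions: HF·pyridine, pyridine, THF, 0 °C to rt
Reagents that add atoms: none
Why: Fluoride-driven desilylation cleaves both Si–O bonds (the tertiary one included) without touching the C4′–O bond, and the pyridine-buffered medium should leave the lactone, the allyl aryl ether and the allylic alcohol intact.

**Compound list**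

1 | 3-methylbut-2-en-1-yl acetate (prenyl acetate) | CC(=O)OCC=C(C)C | starting material
2 | (2E)-3-methyl-4-oxobut-2-en-1-yl acetate | CC(=O)OC/C=C(\C)C=O | intermediate
3 | 4-bromo-2-methylbutan-2-ol | CC(C)(O)CCBr | starting material
4 | [(4-bromo-2-methylbutan-2-yl)oxy]triethylsilane | CC[Si](CC)(CC)OC(C)(C)CCBr | intermediate
5 | [3-methyl-3-(triethylsilyloxy)butyl]magnesium bromide (formed in the flask) | CC[Si](CC)(CC)OC(C)(C)CC[Mg]Br | intermediate
6 | (2E)-4-hydroxy-3,7-dimethyl-7-(triethylsilyloxy)oct-2-en-1-yl acetate, racemic at C4 | CC(=O)OC/C=C(\C)C(O)CCC(C)(C)O[Si](CC)(CC)CC | intermediate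
7 | (2E)-3,7-dimethyl-4-oxo-7-(triethylsilyloxy)oct-2-en-1-yl acetate | CC(=O)OC/C=C(\C)C(=O)CCC(C)(C)O[Si](CC)(CC)CC | intermediate
8 | (2E,4R)-4-hydroxy-3,7-dimethyl-7-(triethylsilyloxy)oct-2-en-1-yl acetate | CC(=O)OC/C=C(\C)[C@H](O)CCC(C)(C)O[Si](CC)(CC)CC | intermediate
9 | (2E,4R)-3,7-dimethyl-4,7-bis(triethylsilyloxy)oct-2-en-1-yl acetate | CC(=O)OC/C=C(\C)[C@H](O[Si](CC)(CC)CC)CCC(C)(C)O[Si](CC)(CC)CC | intermediate
10 | (2E,4R)-3,7-dimethyl-4,7-bis(triethylsilyloxy)oct-2-en-1-ol | OC/C=C(\C)[C@H](O[Si](CC)(CC)CC)CCC(C)(C)O[Si](CC)(CC)CC | intermediate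
11 | 2,4-dihydroxy-5-methoxybenzaldehyde | COc1cc(C=O)c(O)cc1O | starting material
12 | 2-hydroxy-5-methoxy-4-{[(2E,4R)-3,7-dimethyl-4,7-bis(triethylsilyloxy)oct-2-en-1-yl]oxy}benzaldehyde | COc1cc(C=O)c(O)cc1OC/C=C(\C)[C@H](O[Si](CC)(CC)CC)CCC(C)(C)O[Si](CC)(CC)CC | intermediate
13 | (triphenylphosphoranylidene)ketene | O=C=C=P(c1ccccc1)(c1ccccc1)c1ccccc1 | starting material
14 | 2-formyl-4-methoxy-5-{[(2E,4R)-3,7-dimethyl-4,7-bis(triethylsilyloxy)oct-2-en-1-yl]oxy}phenyl (triphenylphosphoranylidene)acetate (formed in the flask) | COc1cc(C=O)c(OC(=O)C=P(c2ccccc2)(c2ccccc2)c2ccccc2)cc1OC/C=C(\C)[C@H](O[Si](CC)(CC)CC)CCC(C)(C)O[Si](CC)(CC)CC | intermediate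
15 | 2,2,2-triphenyl-1,2-oxaphosphetane fused across C3–C4 of the 6-methoxy-7-alkoxychroman-2-one (P on C3, O on C4; formed in the flask) | COc1cc2c(cc1OC/C=C(\C)[C@H](O[Si](CC)(CC)CC)CCC(C)(C)O[Si](CC)(CC)CC)OC(=O)C1C2OP1(c1ccccc1)(c1ccccc1)c1ccccc1 | intermediate
16 | 7-{[(2E,4R)-3,7-dimethyl-4,7-bis(triethylsilyloxy)oct-2-en-1-yl]oxy}-6-methoxy-2H-chromen-2-one | COc1cc2ccc(=O)oc2cc1OC/C=C(\C)[C@H](O[Si](CC)(CC)CC)CCC(C)(C)O[Si](CC)(CC)CC | intermediate
17 | 7-{[(2E,4R)-4,7-dihydroxy-3,7-dimethyloct-2-en-1-yl]oxy}-6-methoxy-2H-chromen-2-one (CNP0197418.1) | COc1cc2ccc(=O)oc2cc1OC/C=C(\C)[C@H](O)CCC(C)(C)O | target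

**Step count**

Total step count: 10.
Longest linear sequence: 9 steps (steps 1 and 3 to 10, from prenyl acetate); step 2 is a one-step side branch.

**Steps most likely to fail, with fallbacks**

Step 9 (key step). The chelated phenol may add only slowly to the cumulated ylide, adventitious water may consume the ylide, or the sequence may stall at the ester ylide. The fallback sets out from 12 and returns at 16, forming C3=C4 first and O1–C2 second. Aldehyde 12 would be treated with methyl (triphenylphosphoranylidene)acetate in CH2Cl2 at room temperature (intermolecular Wittig) to give methyl (2E)-3-(2-hydroxy-5-methoxy-4-{[(2E,4R)-3,7-dimethyl-4,7-bis(triethylsilyloxy)oct-2-en-1-yl]oxy}phenyl)prop-2-enoate F1. Irradiation of F1 at 365 nm in dilute MeCN at room temperature should isomerise the cinnamate to the Z form, which lactonises spontaneously with loss of methanol to 16. The whole detour runs at room temperature, so the allyl aryl ether is not at risk.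

Step 3. The Grignard reagent may attack the acetate carbonyl in competition with the aldehyde, or Wurtz coupling may erode the reagent during magnesium insertion. The fallback sets out from 4 (with 2 as partner) and returns at 8, bypassing steps 4 and 5. Bromide 4 would be converted with NaI in acetone (Finkelstein) into triethyl[(4-iodo-2-methylbutan-2-yl)oxy]silane F2. Iodine–zinc exchange (Et2Zn, CuI cat., 50 °C, volatiles removed) would then give bis[3-methyl-3-(triethylsilyloxy)butyl]zinc F3. Catalytic asymmetric addition of F3 to aldehyde 2 (Ti(OiPr)4, (1S,2S)-N,N′-bis(trifluoromethanesulfonyl)cyclohexane-1,2-diamine cat., toluene, −20 °C) should deliver the alkyl group to the Re face of the formyl carbon and give 8 directly. The ligand enantiomer is chosen by analogy with dialkylzinc additions to benzaldehyde and should be confirmed on the first run. Organozinc reagents do not touch the acetate.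

Step 8. The phenol may also be etherified at the chelated 2-OH or twice, or it may be delivered SN2′ to C3′. The fallback sets out from 10 and returns at 12, replacing redox condensation by phenoxide alkylation. Appel bromination of 10 (CBr4, PPh3, 2,6-lutidine, CH2Cl2, −20 °C) would give (2E,4R)-1-bromo-3,7-dimethyl-4,7-bis(triethylsilyloxy)oct-2-ene F4. F4 would be used at once to alkylate 11 with KHCO3 in MeCN at room temperature to 40 °C. Bicarbonate deprotonates only the more acidic 4-OH, so 12 should result.

**Further compounds**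

F1 | step 9 | methyl (2E)-3-(2-hydroxy-5-methoxy-4-{[(2E,4R)-3,7-dimethyl-4,7-bis(triethylsilyloxy)oct-2-en-1-yl]oxy}phenyl)prop-2-enoate | COC(=O)/C=C/c1cc(OC)c(OC/C=C(\C)[C@H](O[Si](CC)(CC)CC)CCC(C)(C)O[Si](CC)(CC)CC)cc1O
F2 | step 3 | triethyl[(4-iodo-2-methylbutan-2-yl)oxy]silane | CC[Si](CC)(CC)OC(C)(C)CCI
F3 | step 3 | bis[3-methyl-3-(triethylsilyloxy)butyl]zinc | CC[Si](CC)(CC)OC(C)(C)CC[Zn]CCC(C)(C)O[Si](CC)(CC)CC
F4 | step 8 | (2E,4R)-1-bromo-3,7-dimethyl-4,7-bis(triethylsilyloxy)oct-2-ene | BrC/C=C(\C)[C@H](O[Si](CC)(CC)CC)CCC(C)(C)O[Si](CC)(CC)CC
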